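The SMILES describes a cis-fused labdane: H-5, CH3-20, H-9 and the C4 carboxyl share one face. Ring B (C5–C10) is disconnected at C9–C10 and traced back to the five-membered ring (C5, C6, C7, C8, C10) of a cis-hydrindanone built around one catalytically set centre, C10. The C9–C15 chain is hung on C8 by olefination. In the key step the 8,9-diol monomesylate undergoes a semipinacol shift of C10 from C8 to C9. This one operation exploits the C10 (quaternary)–C9 (side chain)–C8 (sp2) triad of ring B. It inserts C9 into the ring, forges the congested C9–C10 bond, creates C9 next to an epimerising carbonyl and leaves the C8 ketone that becomes the exocyclic methylene.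

Key step: step 14

Remark on numbering: labdane numbering is used throughout and β is the face of CH3-20. The descriptors of the SMILES are taken literally (4S,5S,9R,10R,13S, A/B cis).
Assumption: the sense of induction drawn for the ligand in step 3 is assumed. Should it be the opposite, the antipodal ligand is used.

Step 1
Reactants: 1 2-methylcyclopentane-1,3-dione; 2 acrolein
Product: 3 3-(1-methyl-2,5-dioxocyclopentyl)propanal
Conditions: H2O, rt
Reagents that add atoms: none
Why: Michael addition of the acidic 2-alkyl-1,3-dione to acrolein in water is a standard C-alkylation that makes the C10–C1 bond; the product is achiral (C10 is prochiral).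

Step 2
Reactants: 3 3-(1-methyl-2,5-dioxocyclopentyl)propanal; 4 tert-butyl (triphenylphosphoranylidene)acetate
Product: 5 tert-butyl (E)-5-(1-methyl-2,5-dioxocyclopentyl)pent-2-enoate
Conditions: CH2Cl2, rt
Reagents that add atoms: none
Why: Wittig olefination with a stabilised ylide takes the aldehyde only, leaves both ketones alone and gives the E-enoate that carries C4 and C19.

Step 3
Reactants: 5 tert-butyl (E)-5-(1-methyl-2,5-dioxocyclopentyl)pent-2-enoate
Product: 7 tert-butyl (3aS,4S,7aS)-3a-hydroxy-7a-methyl-1-oxooctahydro-1H-indene-4-carboxylate (cis-fused ketol; OH, CH3-20 and ester β), via phenylsilyl ether 6 (not isolated)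
Conditions: Cu(OAc)2·H2O (cat.), (R)-SEGPHOS (cat.), PhSiH3, toluene, −20 °C → rt; then 1 M HCl, THF
Reagents that add atoms: phenylsilane, [SiH3]c1ccccc1 (its silyl group stays only in 6)
Why: Copper hydride-catalysed asymmetric reductive aldol cyclisation: conjugate reduction gives a copper enolate at C4 that adds 6-exo through a chair-like Zimmerman–Traxler array to one of the two enantiotopic ketones, so that the ligand sets C10 while ring strain enforces the cis-fused ketol with OH, CH3-20 and ester on one face (C4 and C5 are reset later).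

Step 4
Reactants: 7 cis-fused ketol
Product: 8 tert-butyl (7aS)-7a-methyl-1-oxo-2,3,5,6,7,7a-hexahydro-1H-indene-4-carboxylate (C4=C5 conjugated ester, C8 ketone)
Conditions: SOCl2, pyridine, CH2Cl2, 0 °C; then DBU (cat.), rt
Reagents that add atoms: none
Why: Thionyl chloride/pyridine dehydration of the tertiary β-hydroxy ester can only use H-4 or H-6 because C10 is quaternary, and DBU gathers the product as the conjugated ester, which removes the provisional centres C4 and C5 and leaves C10 untouched.

Step 5
Reactants: 8 keto enoate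
Product: 9 tert-butyl (1S,7aS)-1-hydroxy-7a-methyl-2,3,5,6,7,7a-hexahydro-1H-indene-4-carboxylate (8β-OH, cis to CH3-20)
Conditions: NaBH4, MeOH, −20 °C
Reagents that add atoms: none
Why: Borohydride reduction: hydride reaches the C8 ketone from the α face, opposite the angular CH3-20, as in the related bicyclic enediones, to give the 8β-alcohol that masks the ketone in step 6 and directs step 7, while the conjugated ester is inert.

Step 6
Reactants: 9 hydroxy enoate
Product: 11 tert-butyl (1S,4S,7aS)-1-hydroxy-4,7a-dimethyl-2,4,5,6,7,7a-hexahydro-1H-indene-4-carboxylate (CH3-18 α, ester β, olefin C5=C6), via dilithium dienolate 10 (not isolated)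
Conditions: LDA (2.3 equiv), THF–DMPU, −78 → −40 °C; MeI, −78 °C; H2O
Reagents that add atoms: methyl iodide, CI; lithium diisopropylamide, [Li+].CC(C)[N-]C(C)C (lithium only in 10)
Why: Deconjugative α-alkylation of an extended ester enolate: LDA removes O–H and the γ-proton H-6, and methyl iodide enters at C4 from the α face, anti to the pseudo-axial CH3-20 that stands 1,3 to it, which sets the quaternary centre (CH3-18 α, ester β) and leaves the olefin at C5=C6.

Step 7
Reactants: 11 hydrindenol
Product: 12 tert-butyl (1S,3aS,4S,7aS)-1-hydroxy-4,7a-dimethyloctahydro-1H-indene-4-carboxylate (cis-hydrindane; H-5, CH3-20, ester and OH all β)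
Conditions: [Ir(cod)(PCy3)(py)]PF6 (cat.), H2, CH2Cl2, rt
Reagents that add atoms: none
Why: Hydroxyl-directed hydrogenation with Crabtree's catalyst: iridium held by the homoallylic 8β-OH of this cyclopent-3-enol delivers H2 to the β face, so that H-5 ends up cis to CH3-20 and to the ester, against the steric bias that would give the trans-hydrindane.

Step 8
Reactants: 12 cis-hydrindanol
Product: 13 tert-butyl (3aS,4S,7aS)-4,7a-dimethyl-1-oxooctahydro-1H-indene-4-carboxylate (cis-hydrindanone)
Conditions: Dess–Martin periodinane, CH2Cl2, rt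
Reagents that add atoms: none
Why: Dess–Martin oxidation returns the C8 ketone under neutral conditions; its only stereogenic neighbour, C10, is quaternary and cannot epimerise.

Step 9
Reactants: 14 (S)-(−)-citronellol
Product: 15 (S)-citronellyl tert-butyldimethylsilyl ether
Conditions: TBSCl, imidazole, CH2Cl2, rt
Reagents that add atoms: tert-butyldimethylsilyl chloride, CC(C)(C)[Si](C)(C)Cl
Why: Standard silylation of the primary alcohol; C13 comes from the chiral pool and is not touched.

Step 10
Reactants: 15 silyl ether
Product: 17 (S)-6-[(tert-butyldimethylsilyl)oxy]-4-methylhexan-1-ol, via ozonide 16 (not isolated)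
Conditions: O3, CH2Cl2, −78 °C; then NaBH4, MeOH, −78 °C → rt
Reagents that add atoms: ozone, [O-][O+]=O
Why: Ozonolysis with reductive borohydride work-up cuts the isopropylidene end off and leaves C9 as a primary alcohol; silyl ether and C13 are inert.

Step 11
Reactants: 17 monoprotected diol
Product: 19 [(S)-6-[(tert-butyldimethylsilyl)oxy]-4-methylhexyl]triphenylphosphonium iodide, via iodide 18 (not isolated)
Conditions: I2, PPh3 (excess), imidazole, MeCN, 0 °C → rt; then reflux
Reagents that add atoms: iodine, II; triphenylphosphine, c1ccc(cc1)P(c1ccccc1)c1ccccc1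
Why: Appel-type iodination followed by SN2 quaternisation of the excess phosphine on heating gives the Wittig salt in one flask, imidazole keeping the medium non-acidic for the silyl ether.

Step 12
Reactants: 13 cis-hydrindanone; 19 phosphonium iodide
Product: 21 tert-butyl (Z,3aS,4S,7aS)-1-[(S)-6-[(tert-butyldimethylsilyl)oxy]-4-methylhexylidene]-4,7a-dimethyloctahydro-1H-indene-4-carboxylate (C8=C9 olefin, chain cis to C10), via ylide 20 (not isolated)
Conditions: NaHMDS, THF, 0 °C; then 13, reflux
Reagents that add atoms: none
Why: Wittig olefination with a non-stabilised ylide makes the C8=C9 bond; kinetic control should place the chain cis to the larger, quaternary C10 (Z), as in the ethylidenation of 17-oxo steroids, and the tert-butyl ester and silyl ether are inert.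

Step 13
Reactants: 21 Z-alkylidene hydrindane
Product: 22 tert-butyl (1S,3aS,4S,7aS)-1-hydroxy-1-[(1R,4S)-6-[(tert-butyldimethylsilyl)oxy]-1-hydroxy-4-methylhexyl]-4,7a-dimethyloctahydro-1H-indene-4-carboxylate (8β,9-diol)
Conditions: OsO4 (cat.), NMO, MeSO2NH2, acetone–H2O, rt
Reagents that add atoms: N-methylmorpholine N-oxide, C[N+]1([O-])CCOCC1 (one O, relayed by osmium); water, O (one O)
Why: Catalytic osmium tetroxide/NMO dihydroxylation adds syn to the only olefin from the convex β face, because C1 of ring A stands pseudo-axial under C8 on the concave α face, which sets C8 (8β-OH) and, through the Z geometry, C9.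

Step 14
Reactants: 22 8β,9-diol
Product: 25 tert-butyl (1S,4aS,5S,8aS)-5-[(S)-5-[(tert-butyldimethylsilyl)oxy]-3-methylpentyl]-1,4a-dimethyl-6-oxodecahydronaphthalene-1-carboxylate (cis-decalone; H-5, H-9, CH3-20 and ester β), via mesylate 23 (not isolated), via 9-epi ketone 24 (not isolated)
Conditions: MsCl, Et3N, CH2Cl2, −20 °C; Et3Al (excess), −78 → 0 °C; MeOH quench, then K2CO3 (cat.), MeOH, rt
Reagents that add atoms: methanesulfonyl chloride, CS(=O)(=O)Cl (stays only in 23)
Why: Sulfene mesylation takes only the secondary 9-OH; triethylaluminium then converts the tertiary 8-OH into an aluminium alkoxide that also binds the mesylate, and the C8–C10 bond, antiperiplanar to C9–OMs, migrates to C9 while the mesylate leaves and C8 becomes the carbonyl carbon. The closest known reaction type is the organoaluminium-promoted semipinacol (pinacol-type) rearrangement of 2-hydroxy mesylates, as used in olefination/dihydroxylation/monosulfonate ring enlargements and in the D-homoannulation of 17-hydroxy-20-sulfonyloxy steroids, whose angular-methyl hydrindane surroundings are the same. No ring is closed from an open chain: the five-membered ring C5–C6–C7–C8–C10 is enlarged to the six-membered ring B by a suprafacial 1,2-alkyl shift with retention at C10, so that the cis fusion and C4, C5, C10 and C13 are not touched. C9 is the only new stereocentre: the shift inverts the mesylate carbon and first gives the 9-epimer 24 with an axial chain, and the carbonyl just created lets carbonate equilibrate it to 25, whose chain is equatorial on ring B in the chair–chair form that avoids a CH3-18/C9 syn-diaxial contact (the minor epimer can be recycled). The step needs migration of C10 and not of C7 and must avoid epoxide closure: the aluminium chelate holds O8 and O9 gauche, which excludes the anti rotamer that an epoxide needs, and in the syn-diol derived from the Z-olefin the rotamer with C10 anti to the mesylate puts C11 between O8 and C10, whereas the one with C7 anti forces C11 between C7 and C10. The higher migratory aptitude of the fully substituted C10 and the relief of the vicinal C8/C10 congestion act in the same direction.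

Step 15
Reactants: 25 cis-decalone
Product: 27 tert-butyl (1S,4aR,5R,8aS)-5-[(S)-5-hydroxy-3-methylpentyl]-1,4a-dimethyl-6-methylidenedecahydronaphthalene-1-carboxylate, via silyl ether 26 (not isolated)
Conditions: Ph3PCH3Br, KOtBu, THF, 0 → 50 °C; then TBAF, rt
Reagents that add atoms: methyltriphenylphosphonium bromide, [Br-].C[P+](c1ccccc1)(c1ccccc1)c1ccccc1 (gives the CH2 of C17)
Why: Wittig methylenation of the C8 ketone, whose C9 centre is already the more stable epimer, followed by fluoride cleavage of the primary silyl ether in the same flask; the hindered tert-butyl ester survives both.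

Step 16
Reactants: 27 C15 alcohol; 28 (E)-caffeic acid
Product: 29 tert-butyl ester of the target (15-O-(E)-caffeate, free catechol)
Conditions: PPh3, DIAD, THF, 0 °C → rt
Reagents that add atoms: none
Why: Mitsunobu esterification activates the primary C15 alcohol and is chemoselective for the carboxyl group of a phenolic acid over its less acidic phenols, so that caffeic acid can be used unprotected; no stereocentre is involved.

Step 17
Reactants: 29 tert-butyl ester
Product: 31 target, (1S,4aR,5R,8aS)-5-[(S)-5-[(E)-3-(3,4-dihydroxyphenyl)prop-2-enoyl]oxy-3-methylpentyl]-1,4a-dimethyl-6-methylidenedecahydronaphthalene-1-carboxylic acid, via tris(trimethylsilyl) derivative 30 (not isolated)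
Conditions: TMSOTf, 2,6-lutidine, CH2Cl2, 0 °C; then aq. citric acid, THF
Reagents that add atoms: trimethylsilyl triflate, C[Si](C)(C)OS(=O)(=O)C(F)(F)F (silyl groups stay only in 30)
Why: Silyl triflate-mediated cleavage of the tert-butyl ester (O-silylation, loss of isobutene) works at the alkyl–oxygen bond and so is insensitive to the hindrance at C4, the lutidine buffer protects the acid-sensitive exocyclic olefin, and the transient silyl ester and aryl silyl ethers fall off in the mildly acidic work-up.

Compound list
1 | 2-methylcyclopentane-1,3-dione | CC1C(=O)CCC1=O | starting material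
2 | acrolein | C=CC=O | starting material
3 | 3-(1-methyl-2,5-dioxocyclopentyl)propanal | CC1(CCC=O)C(=O)CCC1=O | intermediate
4 | tert-butyl (triphenylphosphoranylidene)acetate | CC(C)(C)OC(=O)C=P(c1ccccc1)(c1ccccc1)c1ccccc1 | starting material
5 | tert-butyl (E)-5-(1-methyl-2,5-dioxocyclopentyl)pent-2-enoate | CC1(CC/C=C/C(=O)OC(C)(C)C)C(=O)CCC1=O | intermediate
6 | O-phenylsilyl ether of ketol 7 | O=C1CC[C@@]2(O[SiH2]c3ccccc3)[C@]1(C)CCC[C@@H]2C(=O)OC(C)(C)C | intermediate
7 | tert-butyl (3aS,4S,7aS)-3a-hydroxy-7a-methyl-1-oxooctahydro-1H-indene-4-carboxylate | O=C1CC[C@@]2(O)[C@]1(C)CCC[C@@H]2C(=O)OC(C)(C)C | intermediate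
8 | tert-butyl (7aS)-7a-methyl-1-oxo-2,3,5,6,7,7a-hexahydro-1H-indene-4-carboxylate | O=C1CCC2=C(C(=O)OC(C)(C)C)CCC[C@@]21C | intermediate
9 | tert-butyl (1S,7aS)-1-hydroxy-7a-methyl-2,3,5,6,7,7a-hexahydro-1H-indene-4-carboxylate | O[C@H]1CCC2=C(C(=O)OC(C)(C)C)CCC[C@@]21C | intermediate
10 | dilithium alkoxide–dienolate of 9 | [Li+].[Li+].[O-][C@H]1CC=C2C(=C([O-])OC(C)(C)C)CCC[C@@]21C | intermediate
11 | tert-butyl (1S,4S,7aS)-1-hydroxy-4,7a-dimethyl-2,4,5,6,7,7a-hexahydro-1H-indene-4-carboxylate | O[C@H]1CC=C2[C@]1(C)CCC[C@]2(C)C(=O)OC(C)(C)C | intermediate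
12 | tert-butyl (1S,3aS,4S,7aS)-1-hydroxy-4,7a-dimethyloctahydro-1H-indene-4-carboxylate | O[C@H]1CC[C@H]2[C@]1(C)CCC[C@]2(C)C(=O)OC(C)(C)C | intermediate
13 | tert-butyl (3aS,4S,7aS)-4,7a-dimethyl-1-oxooctahydro-1H-indene-4-carboxylate | O=C1CC[C@H]2[C@]1(C)CCC[C@]2(C)C(=O)OC(C)(C)C | intermediate
14 | (S)-(−)-citronellol | CC(C)=CCC[C@H](C)CCO | starting material
15 | (S)-citronellyl tert-butyldimethylsilyl ether | CC(C)=CCC[C@H](C)CCO[Si](C)(C)C(C)(C)C | intermediate
16 | secondary ozonide of 15 | CC1(C)OOC(CC[C@H](C)CCO[Si](C)(C)C(C)(C)C)O1 | intermediate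
17 | (S)-6-[(tert-butyldimethylsilyl)oxy]-4-methylhexan-1-ol | OCCC[C@H](C)CCO[Si](C)(C)C(C)(C)C | intermediate
18 | (S)-tert-butyl[(6-iodo-3-methylhexyl)oxy]dimethylsilane | ICCC[C@H](C)CCO[Si](C)(C)C(C)(C)C | intermediate
19 | [(S)-6-[(tert-butyldimethylsilyl)oxy]-4-methylhexyl]triphenylphosphonium iodide | [I-].c1ccccc1[P+](c1ccccc1)(c1ccccc1)CCC[C@H](C)CCO[Si](C)(C)C(C)(C)C | intermediate
20 | ylide of 19 | c1ccccc1P(c1ccccc1)(c1ccccc1)=CCC[C@H](C)CCO[Si](C)(C)C(C)(C)C | intermediate
21 | Z-alkylidene cis-hydrindane (C8=C9) | CC(C)(C)[Si](C)(C)OCC[C@@H](C)CC/C=C1/CC[C@H]2[C@]1(C)CCC[C@]2(C)C(=O)OC(C)(C)C | intermediate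
22 | 8β,9-diol (8S,9R) | CC(C)(C)[Si](C)(C)OCC[C@@H](C)CC[C@@H](O)[C@]1(O)CC[C@H]2[C@]1(C)CCC[C@]2(C)C(=O)OC(C)(C)C | intermediate
23 | 9-mesylate of 22 | CC(C)(C)[Si](C)(C)OCC[C@@H](C)CC[C@@H](OS(C)(=O)=O)[C@]1(O)CC[C@H]2[C@]1(C)CCC[C@]2(C)C(=O)OC(C)(C)C | intermediate
24 | 9-epi cis-decalone (chain β, axial) | O=C1CC[C@H]2[C@](C)(CCC[C@]2(C)C(=O)OC(C)(C)C)[C@H]1CC[C@H](C)CCO[Si](C)(C)C(C)(C)C | intermediate
25 | cis-decalone (1S,4aS,5S,8aS; chain α, equatorial) | O=C1CC[C@H]2[C@](C)(CCC[C@]2(C)C(=O)OC(C)(C)C)[C@@H]1CC[C@H](C)CCO[Si](C)(C)C(C)(C)C | intermediate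
26 | 8(17)-methylene silyl ether | C=C1CC[C@H]2[C@](C)(CCC[C@]2(C)C(=O)OC(C)(C)C)[C@@H]1CC[C@H](C)CCO[Si](C)(C)C(C)(C)C | intermediate
27 | 8(17)-methylene C15 alcohol, tert-butyl ester | C=C1CC[C@H]2[C@](C)(CCC[C@]2(C)C(=O)OC(C)(C)C)[C@@H]1CC[C@H](C)CCO | intermediate
28 | (E)-caffeic acid | OC(=O)/C=C/c1ccc(O)c(O)c1 | starting material
29 | tert-butyl ester of the target | C=C1CC[C@H]2[C@](C)(CCC[C@]2(C)C(=O)OC(C)(C)C)[C@@H]1CC[C@H](C)CCOC(=O)/C=C/c1ccc(O)c(O)c1 | intermediate
30 | trimethylsilyl ester bis(trimethylsilyl) ether of the target | C=C1CC[C@H]2[C@](C)(CCC[C@]2(C)C(=O)O[Si](C)(C)C)[C@@H]1CC[C@H](C)CCOC(=O)/C=C/c1ccc(O[Si](C)(C)C)c(O[Si](C)(C)C)c1 | intermediate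
31 | CNP0130717.2 | C=C1CC[C@H]2[C@](C)(CCC[C@]2(C)C(=O)O)[C@@H]1CC[C@H](C)CCOC(=O)/C=C/c1ccc(O)c(O)c1 | target

Total step count: 17. Longest linear sequence: 14 (steps 1–8 and 12–17).

Steps most likely to fail

**Step 14.**
- Risk: the methylene carbon C7 may migrate in competition with C10. The alkoxide may close onto C9 to a spiro-epoxide, the mesylate may eliminate, and the equilibration at C9 may stop at an unfavourable mixture.
- Fallback: it replaces the leaving-group-driven shift by a reversible, strain-driven one. It sets out from 22.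
- Parikh–Doering oxidation of the secondary alcohol gives the α-ketol F1.
- A Lewis acid (Al(OtBu)3 or BF3·OEt2) brings about the α-ketol (acyloin) rearrangement of this 1-acylcyclopentanol to the ring-enlarged 9-hydroxy-8-ketone F2. This is the classical D-homoannulation mode, in which the quaternary carbon migrates.
- SmI2 in THF–MeOH then removes the tertiary α-hydroxyl through a regiodefined samarium enolate. That enolate is protonated from the convex β face, and the route is rejoined at 25.

**Step 7.**
- Risk: the catalyst may fail to reach an olefin flanked by two quaternary carbons, may deactivate, or may deliver hydrogen from the α face once coordination is lost.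
- Fallback: it uses thermodynamic instead of directed control. It sets out from 11.
- Dess–Martin oxidation gives the β,γ-unsaturated ketone F3.
- DBU moves the olefin into conjugation by reversible γ-protonation at C5. This should settle on the cis-fused enone F4, because a trans-fused cyclopentenone is strained.
- Hydrogenation over Pd/C then gives 13, so that step 8 is no longer needed.

**Step 12.**
- Risk: the basic ylide may enolise the hindered ketone instead of adding to it. The Z geometry, on which the rotamer argument of step 14 rests, may also erode.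
- Fallback: it makes the C8–C9 bond by carbonyl addition of a weakly basic carbanion. It sets out from 15 and 13.
- Ozonolysis of 15 with Me2S work-up gives the aldehyde F5.
- MeSeH/ZnCl2 converts F5 into the bis(methylseleno)acetal F6.
- Selenium–lithium exchange with n-BuLi and addition to 13 from the convex face gives the β-hydroxyselenide F7 (both C9 epimers).
- Se-methylation with MeOTf turns selenium into a leaving group and triggers the same 1,2-shift of the more substituted carbon.
- Carbonate equilibration then rejoins the route at 25, bypassing 21–24.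

Further compounds
F1 | step 14 | α-ketol, 8β-hydroxy-9-ketone on the cis-hydrindane | CC(C)(C)[Si](C)(C)OCC[C@@H](C)CCC(=O)[C@]1(O)CC[C@H]2[C@]1(C)CCC[C@]2(C)C(=O)OC(C)(C)C
F2 | step 14 | ring-enlarged 9β-hydroxy-8-ketone (cis-decalone ketol) | O=C1CC[C@H]2[C@](C)(CCC[C@]2(C)C(=O)OC(C)(C)C)[C@]1(O)CC[C@H](C)CCO[Si](C)(C)C(C)(C)C
F3 | step 7 | β,γ-unsaturated ketone (C5=C6, C8 ketone) | O=C1CC=C2[C@]1(C)CCC[C@]2(C)C(=O)OC(C)(C)C
F4 | step 7 | cis-fused conjugated enone (C6=C7, H-5 β) | O=C1C=C[C@H]2[C@]1(C)CCC[C@]2(C)C(=O)OC(C)(C)C
F5 | step 12 | (S)-6-[(tert-butyldimethylsilyl)oxy]-4-methylhexanal | O=CCC[C@H](C)CCO[Si](C)(C)C(C)(C)C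
F6 | step 12 | bis(methylseleno)acetal of F5 | C[Se]C([Se]C)CC[C@H](C)CCO[Si](C)(C)C(C)(C)C
F7 | step 12 | β-hydroxyselenide (8α-OH, C9 epimers) | C[Se]C(CC[C@H](C)CCO[Si](C)(C)C(C)(C)C)[C@@]1(O)CC[C@H]2[C@]1(C)CCC[C@]2(C)C(=O)OC(C)(C)C
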